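Colleague, you asked for a quick number for the flask with 0.0110 M of reagent; here is what the runs allow, and the hunch you gave us.

| flask | substrate | reagent | free catalyst | remark | time |
|---|---|---|---|---|---|
| dusk | 0.010 M | 0.015 M | 100 µM | run made earlier |  |
| summer | 0.010 M | 0.024 M | 100 µM | run made earlier |  |
| flask | 0.010 M | 0.0110 M | 100 µM |  | 20 h |

| run | time / h | product / % | substrate / % |
|---|---|---|---|
| dusk | 1.50 | 5.2 | 94.5 |
| dusk | 5.00 | 18.1 | 82.5 |
| dusk | 8.00 | 27.7 | 72.7 |
| dusk | 12.0 | 39.1 | 61.1 |
| dusk | 20.0 | 56.9 | 43.2 |
| dusk | 25.0 | 65.6 | 33.9 |
| summer | 1.50 | 5.5 | 94.0 |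
| summer | 5.00 | 18.2 | 81.9 |
| summer | 8.00 | 27.8 | 72.2 |
| summer | 12.0 | 39.1 | 60.5 |
| summer | 20.0 | 56.6 | 43.7 |
| summer | 25.0 | 64.8 | 33.7 |

(each reading ± 0.5 percentage points)



- concentration of product at 20 h, in M
- concentration of substrate at 20 h, in M

The dusk and summer runs, whose reagent charges differ 1.60-fold, read 56.9% and 56.6% product at 20.0 h, the same within the scatter. So we follow one substrate molecule through two forks. At the first it has or has not reacted by the asked time, and between the reagent charges of those runs that chance shows no dependence on reagent beyond the scatter. At the second a reagent must be there for it, and we assume one reagent per product, since the readings give substrate and product but not reagent. We therefore carry the reagent demand, the substrate charge times that chance, 0.00568 M, and, with the substrate charge, the free catalyst charge and the time held, take as product the lesser of demand and reagent charge.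

In this flask the demand is about half of the charge, so we commit to 0.00568 M of product and 0.00432 M of substrate. The risk is that, at one reagent per product, this flask's reagent would end at 0.00532 M, lower than the 0.00844 M we reckon the same way for the last dusk reading. Your forecast weighs that stretch and gives less product than we do: 0.0054 M (0.0045 M to 0.0058 M) and 0.0046 M of substrate (0.0042 M to 0.0055 M), with the ground “If reagent saturation begins to fail, the reaction slows somewhat”.

The flask gives 0.00565 M of product and 0.00434 M of substrate, inside both your ranges.

    catalyst intermediate C ⇌ catalyst intermediate D (K = 0.430, k = 90.0 h⁻¹)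
    reagent + free catalyst → catalyst intermediate A (k = 35000 M⁻¹ h⁻¹)
    catalyst intermediate D → free catalyst + product (k = 140 h⁻¹)
    catalyst intermediate A → catalyst intermediate B (k = 140 h⁻¹)
    substrate + catalyst intermediate B ⇌ catalyst intermediate C (K = 14.0 M⁻¹, k = 9500 M⁻¹ h⁻¹)

The demand leaves 48.4% of this flask's reagent charge, and the flask holds 48% at 20 h. Now take the neighbouring flask charged with 0.0044 M of reagent and the same substrate: its demand is still 0.00568 M, more than that charge, so the reagent there is the limiting reagent, and we reckon 0.0044 M of product and 0.00560 M of substrate. That neighbouring flask ends with 0.00440 M of product, 0.00560 M of substrate and 0% of its reagent at 20.0 h.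

The runs are calculated for substances that don't exist; noise was put on by code.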